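**Strategy.** Ring A is disconnected at C8–O and C4a–C5. This leaves ring B as a 4-methoxy-2-pyranone whose C3 (the later C8a) carries a 3-oxobut-1-ynyl group, and ring C as a phenol whose neighbouring hydroxyl is benzyl-protected. The key step exploits the 1,3 relation of the C8 aryloxy group and the C6 hydroxyl on ring A, a masked β-aryloxy enone lying between the fusion carbons C8a and C4a. Phenoxide conjugate addition to the ynone makes the hindered diaryl ether bond, and the acetyl enolate then displaces methoxide at pyranone C4 (C4a) to close and aromatise ring A in the same flask. Debenzylation ends the synthesis.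

Key step: step 10

Remark: isocoumarin numbering is used for rings A and B (C1 lactone carbonyl, O2, C3 bearing the pentyl group, C4, C4a, C5 to C8, C8a), and ring C is the aryloxy ring. The target has no stereocentre, so but-3-yn-2-ol is used as the racemate.

**Route**

Step 1
Reactants: 1 4-hydroxy-6-methyl-2H-pyran-2-one; 2 1-iodobutane
Product: 3 4-hydroxy-6-pentyl-2H-pyran-2-one
Conditions: LiN(i-Pr)2 (2.4 equiv), THF–DMPU, −78 °C; then 2, −78 to 0 °C; aq. HCl
Reagents that add atoms: none
Why: Double deprotonation gives the oxido/6-methylene dianion, which alkylates at the more basic terminal carbanion (dianion γ-alkylation of a vinylogous β-dicarbonyl), a known reaction of this lactone with primary alkyl halides.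

Step 2
Reactants: 3 4-hydroxy-6-pentyl-2H-pyran-2-one
Product: 4 4-methoxy-6-pentyl-2H-pyran-2-one
Conditions: Me2SO4 (1.1 equiv), K2CO3, acetone, reflux
Reagents that add atoms: dimethyl sulfate, COS(=O)(=O)OC
Why: Williamson-type O-alkylation of the vinylogous acid with a hard methylating agent should give the 4-methoxy-2-pyranone as the main regioisomer, as is known for the 6-methyl analogue.

Step 3
Reactants: 4 4-methoxy-6-pentyl-2H-pyran-2-one
Product: 5 3-iodo-4-methoxy-6-pentyl-2H-pyran-2-one
Conditions: N-iodosuccinimide (1.1 equiv), CF3CO2H (cat.), MeCN, rt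
Reagents that add atoms: N-iodosuccinimide, O=C1CCC(=O)N1I
Why: Electrophilic iodination should occur at C3, which is the β-carbon of both the methyl enol ether and the ring enol ether and therefore the most nucleophilic position of a 4-methoxy-2-pyranone.

Step 4
Reactants: 5 3-iodo-4-methoxy-6-pentyl-2H-pyran-2-one; 6 but-3-yn-2-ol (racemic)
Product: 7 3-(3-hydroxybut-1-yn-1-yl)-4-methoxy-6-pentyl-2H-pyran-2-one (racemic)
Conditions: PdCl2(PPh3)2 (3 mol %), CuI (5 mol %), Et3N, THF, rt to 45 °C
Reagents that add atoms: none
Why: Sonogashira coupling, in which the electron-poor C3–I bond adds readily to zerovalent palladium and the free propargylic alcohol is tolerated, under conditions mild enough to leave the lactone and the enol ether intact.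

Step 5
Reactants: 7 3-(3-hydroxybut-1-yn-1-yl)-4-methoxy-6-pentyl-2H-pyran-2-one (racemic)
Product: 8 4-methoxy-3-(3-oxobut-1-yn-1-yl)-6-pentyl-2H-pyran-2-one
Conditions: Dess–Martin periodinane (1.2 equiv), CH2Cl2, 0 °C to rt
Reagents that add atoms: none
Why: Dess–Martin oxidation of a secondary propargylic alcohol is fast and non-nucleophilic, so the electrophilic ynone and the pyranone are not exposed to base or amine; the racemic carbinol centre disappears here.

Step 6
Reactants: 9 olivetol (5-pentylbenzene-1,3-diol)
Product: 11 2,4-dihydroxy-6-pentylbenzaldehyde, via iminium chloride 10 (not isolated)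
Conditions: POCl3 (1.2 equiv), DMF, 0 °C to rt; then aq. NaOAc, 50 °C
Reagents that add atoms: N,N-dimethylformamide, CN(C)C=O; water, O
Why: Vilsmeier–Haack formylation of the resorcinol should attack the ring carbon ortho to one hydroxyl and para to the other (next to the pentyl group), as is established for olivetol and orcinol, and the iminium salt is hydrolysed on work-up.

Step 7
Reactants: 11 2,4-dihydroxy-6-pentylbenzaldehyde
Product: 12 2-hydroxy-4-methoxy-6-pentylbenzaldehyde
Conditions: MeI (1.05 equiv), K2CO3 (1.0 equiv), acetone, rt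
Reagents that add atoms: iodomethane, CI
Why: Williamson etherification selective for the 4-hydroxyl, which is the more acidic one (para to the formyl group) and is not tied up in the hydrogen bond that deactivates the 2-hydroxyl.

Step 8
Reactants: 12 2-hydroxy-4-methoxy-6-pentylbenzaldehyde
Product: 13 2-(benzyloxy)-4-methoxy-6-pentylbenzaldehyde
Conditions: BnBr (1.2 equiv), K2CO3, DMF, 60 °C
Reagents that add atoms: benzyl bromide, BrCc1ccccc1
Why: Williamson benzylation of the remaining chelated phenol under slightly more forcing conditions, with no other alkylatable site in the molecule.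

Step 9
Reactants: 13 2-(benzyloxy)-4-methoxy-6-pentylbenzaldehyde
Product: 15 2-(benzyloxy)-4-methoxy-6-pentylphenol, via aryl formate 14 (not isolated)
Conditions: mCPBA (1.3 equiv), CH2Cl2, 0 °C to rt; then K2CO3 (cat.), MeOH, rt
Reagents that add atoms: 3-chloroperoxybenzoic acid, OOC(=O)c1cccc(Cl)c1
Why: Baeyer–Villiger (Dakin-type) oxidation, in which the electron-rich aryl group migrates in preference to hydride, followed by mild methanolysis of the formate that leaves the benzyl and methyl ethers untouched.

Step 10
Reactants: 8 4-methoxy-3-(3-oxobut-1-yn-1-yl)-6-pentyl-2H-pyran-2-one; 15 2-(benzyloxy)-4-methoxy-6-pentylphenol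
Product: 18 8-[2-(benzyloxy)-4-methoxy-6-pentylphenoxy]-6-hydroxy-3-pentyl-1H-isochromen-1-one, via Z-aryloxy enone 16 (not isolated), via E-aryloxy enone 17 (not isolated)
Conditions: 15 (1.3 equiv), Cs2CO3 (2.5 equiv), DMF, 0 °C to rt; then 80 °C; aq. NH4Cl
Reagents that add atoms: none
Why: Proposed new method: the cesium phenoxide of 15 adds to the alkyne carbon β to the ketone of 8 (oxa-Michael, C8–O) to give enone 16, which equilibrates by reversible phenoxide addition–elimination to the E isomer 17 that places the acetyl group beside the pyranone; deprotonation of the acetyl methyl then gives a cross-conjugated dienolate whose terminal carbon (C5) bonds to the methoxy-bearing pyranone carbon (C4a), methoxide is expelled and the resulting dienone enolises to the C6 phenol. The closest known reaction types are the base-catalysed conjugate addition of phenols to ynones and the annulation of a benzo ring onto a 4-methoxy-2-pyranone by carbanion attack at C4 with loss of methanol; joining them in one flask on a 3-alkynylpyranone is untested. Ring A closes by a 6-endo-trig vinylogous addition–elimination, equivalent to a 6π electrocyclisation of the oxido-triene C5=C6–C7=C8–C8a=C4a followed by loss of methanol, and no stereocentre is created. The phenoxide must choose the ynone over C4 and C6 of the pyranone, which the much higher electrophilicity of the ynone at 0 °C should secure, and the adduct must reach the E geometry, which the reversibility of the addition and the irreversible aromatisation should secure. The enolate carbon must attack C4a and not the lactone carbonyl C1 or react through oxygen: only C4a ends a continuous triene, the lactone carbonyl is a deactivated vinylogous carbonate, and only C–C closure leads to an aromatic ring. Excess 15 buffers the released methoxide and, together with complete addition before heating, keeps the product phenoxide from adding to unreacted 8.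

Step 11
Reactants: 18 8-[2-(benzyloxy)-4-methoxy-6-pentylphenoxy]-6-hydroxy-3-pentyl-1H-isochromen-1-one
Product: 19 6-hydroxy-8-(2-hydroxy-4-methoxy-6-pentylphenoxy)-3-pentyl-1H-isochromen-1-one
Conditions: BCl3 (3 equiv), pentamethylbenzene (4 equiv), CH2Cl2, −78 °C; MeOH, then H2O
Reagents that add atoms: none
Why: Lewis-acid debenzylation in which pentamethylbenzene traps the benzyl cation (Friedel–Crafts), so the electron-rich ring C should not be C-benzylated and the aryl methyl ether, diaryl ether and lactone should survive at −78 °C.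

**Compound list**

1 | 4-hydroxy-6-methyl-2H-pyran-2-one (triacetic acid lactone) | Cc1cc(O)cc(=O)o1 | starting material
2 | 1-iodobutane | CCCCI | starting material
3 | 4-hydroxy-6-pentyl-2H-pyran-2-one | CCCCCc1cc(O)cc(=O)o1 | intermediate
4 | 4-methoxy-6-pentyl-2H-pyran-2-one | CCCCCc1cc(OC)cc(=O)o1 | intermediate
5 | 3-iodo-4-methoxy-6-pentyl-2H-pyran-2-one | CCCCCc1cc(OC)c(I)c(=O)o1 | intermediate
6 | but-3-yn-2-ol (racemic) | CC(O)C#C | starting material
7 | 3-(3-hydroxybut-1-yn-1-yl)-4-methoxy-6-pentyl-2H-pyran-2-one (racemic) | CCCCCc1cc(OC)c(C#CC(C)O)c(=O)o1 | intermediate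
8 | 4-methoxy-3-(3-oxobut-1-yn-1-yl)-6-pentyl-2H-pyran-2-one | CCCCCc1cc(OC)c(C#CC(C)=O)c(=O)o1 | intermediate
9 | olivetol (5-pentylbenzene-1,3-diol) | CCCCCc1cc(O)cc(O)c1 | starting material
10 | N-[(2,4-dihydroxy-6-pentylphenyl)methylidene]-N-methylmethanaminium chloride (not isolated) | CCCCCc1cc(O)cc(O)c1C=[N+](C)C.[Cl-] | intermediate
11 | 2,4-dihydroxy-6-pentylbenzaldehyde | CCCCCc1cc(O)cc(O)c1C=O | intermediate
12 | 2-hydroxy-4-methoxy-6-pentylbenzaldehyde | CCCCCc1cc(OC)cc(O)c1C=O | intermediate
13 | 2-(benzyloxy)-4-methoxy-6-pentylbenzaldehyde | CCCCCc1cc(OC)cc(OCc2ccccc2)c1C=O | intermediate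
14 | 2-(benzyloxy)-4-methoxy-6-pentylphenyl formate (not isolated) | CCCCCc1cc(OC)cc(OCc2ccccc2)c1OC=O | intermediate
15 | 2-(benzyloxy)-4-methoxy-6-pentylphenol | CCCCCc1cc(OC)cc(OCc2ccccc2)c1O | intermediate
16 | 3-{(1Z)-1-[2-(benzyloxy)-4-methoxy-6-pentylphenoxy]-3-oxobut-1-en-1-yl}-4-methoxy-6-pentyl-2H-pyran-2-one (not isolated) | CC(=O)/C=C(\Oc1c(OCc2ccccc2)cc(OC)cc1CCCCC)c1c(OC)cc(CCCCC)oc1=O | intermediate
17 | 3-{(1E)-1-[2-(benzyloxy)-4-methoxy-6-pentylphenoxy]-3-oxobut-1-en-1-yl}-4-methoxy-6-pentyl-2H-pyran-2-one (not isolated) | CC(=O)/C=C(/Oc1c(OCc2ccccc2)cc(OC)cc1CCCCC)c1c(OC)cc(CCCCC)oc1=O | intermediate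
18 | 8-[2-(benzyloxy)-4-methoxy-6-pentylphenoxy]-6-hydroxy-3-pentyl-1H-isochromen-1-one | CCCCCc1cc2cc(O)cc(Oc3c(OCc4ccccc4)cc(OC)cc3CCCCC)c2c(=O)o1 | intermediate
19 | 6-hydroxy-8-(2-hydroxy-4-methoxy-6-pentylphenoxy)-3-pentyl-1H-isochromen-1-one (NP-007099) | CCCCCc1cc2cc(O)cc(Oc3c(O)cc(OC)cc3CCCCC)c2c(=O)o1 | target

**Step count and risks**

Total step count: 11. Longest linear sequence: 7 steps (steps 1, 2, 3, 4, 5, 10, 11); the phenol arm (steps 6 to 9) joins at step 10.

Steps most likely to fail:

Step 10 (proposed new method). The cascade may stall at the enone stage if carbonate does not deprotonate the acetyl methyl. The adduct may not reach the E geometry. The dienolate may close on the lactone carbonyl or through oxygen. The liberated product phenoxide may consume ynone. The fallback uses known chemistry only; it sets out from 15 and comes back to the route at 19. The C8–O bond is made by cross-coupling on a ring A that is already aromatic, and ring B is built afterwards.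
- Commercial ethyl 2,4-dihydroxy-6-methylbenzoate is benzylated at the non-chelated 4-hydroxyl (BnBr, K2CO3, acetone) to give ethyl 4-(benzyloxy)-2-hydroxy-6-methylbenzoate F1.
- Tf2O and pyridine convert F1 into ethyl 4-(benzyloxy)-2-methyl-6-{[(trifluoromethyl)sulfonyl]oxy}benzoate F2.
- A palladium-catalysed C–O coupling of F2 with 15 (Pd(OAc)2, 2-di-tert-butylphosphino-2′,4′,6′-triisopropylbiphenyl, K3PO4, toluene, 100 °C), a reaction type that accepts ortho-disubstituted phenols, should give ethyl 4-(benzyloxy)-2-[2-(benzyloxy)-4-methoxy-6-pentylphenoxy]-6-methylbenzoate F3.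
- Lateral lithiation of the toluate methyl group (LiN(i-Pr)2, THF, −78 °C) and acylation with methyl hexanoate give ethyl 4-(benzyloxy)-2-[2-(benzyloxy)-4-methoxy-6-pentylphenoxy]-6-(2-oxoheptyl)benzoate F4.
- Acid-catalysed enol lactonisation (TsOH, toluene, reflux) then closes ring B to 6-(benzyloxy)-8-[2-(benzyloxy)-4-methoxy-6-pentylphenoxy]-3-pentyl-1H-isochromen-1-one F5.
- The conditions of step 11 remove both benzyl ethers of F5 and deliver 19.

Step 1. Formation of the dilithio species may be incomplete because of poor solubility, and the side chain may be alkylated twice or the oxygen alkylated. The fallback assembles the pentyl-substituted ring de novo instead of alkylating a preformed one. It uses none of the numbered compounds before 3, because commercial methyl acetoacetate and methyl hexanoate replace 1 and 2, and it comes back to the route at 3. The dianion of methyl acetoacetate (NaH, then n-BuLi, THF, 0 °C) is acylated at its terminal carbon by methyl hexanoate to give methyl 3,5-dioxodecanoate F6. F6 cyclises with DBU in refluxing toluene, with loss of methanol, to 3.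

Step 4. The alkyne may homocouple oxidatively under copper catalysis, the iodopyranone may degrade in the presence of amine and iodide, and the coupled alkyne may cyclise onto the neighbouring methoxy oxygen under metal activation. The fallback is a copper-free and amine-free Negishi alkynylation; it sets out from 5 and 6 and comes back to the route at 7. Alcohol 6 is silylated (TBSCl, imidazole, DMF) to tert-butyl(but-3-yn-2-yloxy)dimethylsilane F7. F7 is converted into its alkynylzinc chloride (n-BuLi, THF, −78 °C; ZnCl2) and coupled with 5 (Pd(PPh3)4, THF, rt) to give 3-{3-[(tert-butyldimethylsilyl)oxy]but-1-yn-1-yl}-4-methoxy-6-pentyl-2H-pyran-2-one F8. Desilylation (n-Bu4NF, AcOH, THF) then gives 7.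

Further compounds
F1 | step 10 | ethyl 4-(benzyloxy)-2-hydroxy-6-methylbenzoate | CCOC(=O)c1c(C)cc(OCc2ccccc2)cc1O
F2 | step 10 | ethyl 4-(benzyloxy)-2-methyl-6-{[(trifluoromethyl)sulfonyl]oxy}benzoate | CCOC(=O)c1c(C)cc(OCc2ccccc2)cc1OS(=O)(=O)C(F)(F)F
F3 | step 10 | ethyl 4-(benzyloxy)-2-[2-(benzyloxy)-4-methoxy-6-pentylphenoxy]-6-methylbenzoate | CCOC(=O)c1c(C)cc(OCc2ccccc2)cc1Oc1c(OCc2ccccc2)cc(OC)cc1CCCCC
F4 | step 10 | ethyl 4-(benzyloxy)-2-[2-(benzyloxy)-4-methoxy-6-pentylphenoxy]-6-(2-oxoheptyl)benzoate | CCCCCC(=O)Cc1cc(OCc2ccccc2)cc(Oc2c(OCc3ccccc3)cc(OC)cc2CCCCC)c1C(=O)OCC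
F5 | step 10 | 6-(benzyloxy)-8-[2-(benzyloxy)-4-methoxy-6-pentylphenoxy]-3-pentyl-1H-isochromen-1-one | CCCCCc1cc2cc(OCc3ccccc3)cc(Oc3c(OCc4ccccc4)cc(OC)cc3CCCCC)c2c(=O)o1
F6 | step 1 | methyl 3,5-dioxodecanoate | CCCCCC(=O)CC(=O)CC(=O)OC
F7 | step 4 | tert-butyl(but-3-yn-2-yloxy)dimethylsilane (racemic) | CC(C#C)O[Si](C)(C)C(C)(C)C
F8 | step 4 | 3-{3-[(tert-butyldimethylsilyl)oxy]but-1-yn-1-yl}-4-methoxy-6-pentyl-2H-pyran-2-one (racemic) | CCCCCc1cc(OC)c(C#CC(C)O[Si](C)(C)C(C)(C)C)c(=O)o1
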